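## The problem

Target 20 is a benzophenone whose ring A is hexasubstituted. Three oxygens (the C5 methyl ether, the C7 hydroxyl and the pyran oxygen on C8a) alternate with three carbon substituents (C4 of the dihydropyran on C4a, the branched C10 chain on C6 and the 3-hydroxybenzoyl group on C8), so every group must be placed regiospecifically on a crowded ring with no free position left for correction. The dihydropyran is fused to ring A across C4a–C8a, and ring B is held only through the ketone. There are two stereocentres, C3 (R, the pyran carbinol) and C2′ of the side chain (R, bearing the isopropenyl group). The flat arene and seven bonds separate them, so neither can direct the other: one is taken from the chiral pool and one is set by a reagent. The side chain holds two 1,1-disubstituted alkenes arranged as a 1,5-diene. They rule out hydrogenation, strong acid (Markovnikov closure onto the neighbouring C7 hydroxyl), free electrophilic halogen and prolonged strong heating (Cope rearrangement through C2′). C2′ is allylic and would epimerise or slip into conjugation if a carbonyl group ever stood next to it. The three phenols are acidic and oxidisable, and the two that flank the ketone are hydrogen-bonded and nearly indistinguishable. The feature that opens the endgame is that O1–C2(Me2)–C3(OH)–C4 is a 3-methylbut-2-enyl group on C4a, oxidised at C3 and closed onto the C8a oxygen. Because the C5 oxygen on the other side of C4a is methylated, only the C8a hydroxyl can reach it, and until that closure the two ortho oxygens of ring A never have to be told apart.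

## Retrosynthesis

**Pyran ring (20 to 17).** The O1–C2 bond is cut and the C3 oxygen removed, which leads through epoxy triphenol 19 and silylated epoxide 18 to the prenylated benzophenone 17, with all three phenols as tert-butyldimethylsilyl ethers. Cutting O1–C8a instead would need an activated haloarene and deprotections after ring closure. Cutting C4–C4a would put the new stereocentre into an alkylating agent. Precursor 17 has one ring and one stereocentre fewer than 20. The forward reaction must oxidise the trisubstituted alkene ahead of the two 1,1-disubstituted ones, choose one alkene face by reagent control, and open the epoxide at its tertiary carbon under acid mild enough for the diene. The silyl groups are there so that no phenoxide is present during the basic oxidation.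

**Side chain (17 to 15 and 7).** The aryl–CH2 bond at C6 is cut, giving aryl bromide 15 and iodide 7, which are joined through alkylzinc 16. A cut one bond further out would place the reacting centre on C2′ itself. Friedel–Crafts acylation followed by reduction would put a carbonyl next to C2′. Direct C-alkylation of a phloroglucinol by a β-branched, non-allylic halide is not viable. Bromide 15 has no stereocentre and 7 carries only C2′. The coupling must tolerate a diaryl ketone and aryl silyl ethers, and must beat β-hydride elimination at a bromide with two ortho substituents.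

**Prenyl group and halogens (15 to 11).** The C4a–CH2 bond is cut back to aryl iodide 14, then the three O–Si bonds to 13, then C–I to 12 and C–Br to 11. Direct C-prenylation of such ketones with prenyl bromide gives C/O and mono/bis mixtures, and halogenation after prenylation would attack the alkene. Two halogens of different reactivity on the two equivalent ring positions of 11 fix the order of the couplings, and since those positions are equivalent it does not matter which halogen ends where. The forward steps need clean monohalogenation (bromine first, then iodine) and an iodide-selective coupling that delivers the prenyl group through its primary carbon.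

**Ring A core (11 to 8 and 9).** The O–CH3 bond is cut to tetrol 10 and the aryl–carbonyl bond to phloroglucinol 8 and 3-hydroxybenzoic acid 9. Acylating the symmetric triol raises no regiochemical question, whereas acylating a ready-made monomethyl ether would give two isomers. The methylation must single out the phenol para to the ketone by its acidity.

**C10 chain (7 to 1).** The C–I bond of 7 is traced back to the carboxyl group of acid 5 (through thiohydroxamate ester 6), the terminal methylene to the ketone of 4, the acid to aldehyde 3, and the open chain to the ring alkene of (R)-limonene 1 (through ozonide 2). C4 of limonene already carries the isopropenyl group and both arms of C2′ in the correct absolute sense. Ring cleavage leaves the arm towards the arene one carbon too long. Excising that carbon through a radical keeps the neighbouring stereocentre tetrahedral and never places a carbonyl group beside it, which every enolate-based degradation would do. The forward steps need selective ozonolysis of the ring alkene and a radical capture faster than cyclisation onto the pendant alkene.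

## Roads not taken

**Alternative 1:** Ring A would be built by a Danheiser benzannulation. The cut runs through C7–C8, C8a–C4a and C6–C7. Cyclobutenone A2 is heated with siloxyalkyne A3. The derived vinylketene adds across the alkyne, and four-electron opening followed by six-electron closure gives phenol A1, with the C7 hydroxyl free, the C8a oxygen silylated and the ketone still a silylated benzhydrol.
- Merits: the route is convergent and every substituent is placed by the mechanism. It is better than the chosen plan in that the two ortho oxygens are differentiated from the start and no halogenation or coupling has to be done on a crowded arene.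
- Weak points: A2, with three different substituents including the chiral chain, and A3 each need their own multistep synthesis. The thermal step exposes the 1,5-diene to Cope rearrangement through C2′. A1 still needs selective desilylation, oxidation of the benzhydrol, and the whole epoxidation–closure for C3.
- Comparison: the chosen plan is shorter, uses a cheap symmetric core and never needs the oxygen differentiation that this alternative delivers.

**Alternative 2:** Ring A would be closed by a polyketide-type Claisen condensation, cutting C8–C8a. With Mg(OMe)2 the doubly activated methylene of tetracarbonyl ester A5 attacks its own ester group, and enolisation gives trihydroxybenzophenone A4.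
- Merits: the arene appears with all three carbon substituents in place, and no halogen, tin or palladium chemistry on the ring is needed. In that respect it is cleaner than the chosen plan.
- Weak points: A5 is a doubly α-branched polycarbonyl chain that is long to assemble and exists as tautomer mixtures. Aldol closure and lactonisation to a pyranone compete with the desired mode. A4 has three free ring-A phenols, so the C5 oxygen must be methylated selectively while flanked by two alkyl groups, and the ring-B allyl ether must still be removed.
- Comparison: the chosen plan sets predictable bond-forming steps against this, and places the methyl group while only one strongly acidic phenol is present.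

**Alternative 3:** The pyran would be closed at the other C–O bond, cutting O1–C8a. KN(SiMe3)2 deprotonates the tertiary alcohol of fluoroarene A7, and the alkoxide displaces fluoride ortho to the ketone to give chroman A6.
- Merits: ring size is fixed by connectivity, so the 5-exo versus 6-endo question of the chosen plan does not arise, and C3 can be set earlier and independently. On that point this road is the safer one.
- Weak points: the substitution must occur on a ring carrying two methoxy donors, activated by a single ketone that two ortho groups twist out of conjugation. A7 is a hexasubstituted fluoroarene needing a longer build-up. A6 still requires selective cleavage of the C7 methyl ether beside the C5 one with a Lewis acid, acidic removal of the methoxymethyl group, and desilylation, all in the presence of the acid-sensitive diene.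
- Comparison: the chosen plan relies on Markovnikov opening of a trisubstituted epoxide, a well-precedented preference, and ends in the target with fluoride and a trace of acid only.

Key step: step 12

Abbreviation and numbering: TBS = tert-butyldimethylsilyl; ring-A positions are given in the chroman numbering of 20, and C2′ is the side-chain carbon bearing the isopropenyl group.

Assumption: for an aryl-CH2–CH=CMe2 alkene the D-fructose-derived ketone is taken to give the (R)-epoxide, as the spiro transition-state model predicts for R–CH=CMe2 alkenes; if the sense were opposite, the enantiomeric ketone would be used.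

## Route

Step 1
Reactants: 1 (R)-limonene
Product: 3 (3R)-6-oxo-3-(prop-1-en-2-yl)heptanal, via bicyclic ozonide 2 (not isolated)
Conditions: O3 (1.0 equiv, Sudan red 7B end-point), CH2Cl2, −78 °C; then PPh3, −78 °C → rt
Reagents that add atoms: ozone, [O-][O+]=O
Why: Ozonolysis: electrophilic ozone attacks the trisubstituted ring alkene ahead of the 1,1-disubstituted isopropenyl group when dosed to one equivalent at low temperature, and reduction of ozonide 2 gives the keto aldehyde. C4 of limonene is not touched and becomes C3 of 3.

Step 2
Reactants: 3 (3R)-6-oxo-3-(prop-1-en-2-yl)heptanal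
Product: 4 (3R)-6-oxo-3-(prop-1-en-2-yl)heptanoic acid
Conditions: NaClO2, NaH2PO4, 2-methylbut-2-ene, t-BuOH–H2O, 0 °C → rt
Reagents that add atoms: sodium chlorite, [Na+].[O-]Cl=O
Why: Pinnick oxidation converts only the aldehyde at pH 3–4, and the excess 2-methylbut-2-ene traps HOCl before it can add to the isopropenyl group. The stereocentre is β to both carbonyl groups and cannot epimerise.

Step 3
Reactants: 4 (3R)-6-oxo-3-(prop-1-en-2-yl)heptanoic acid
Product: 5 (3R)-6-methyl-3-(prop-1-en-2-yl)hept-6-enoic acid
Conditions: Ph3PCH3Br (2.5 equiv), KOtBu (3.4 equiv), THF, 0 °C → rt; aqueous NaH2PO4 work-up (pH 4)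
Reagents that add atoms: methyltriphenylphosphonium bromide, C[P+](c1ccccc1)(c1ccccc1)c1ccccc1.[Br-]
Why: Wittig methylenation: the carboxylate formed by the first equivalent of base is inert to the ylide, so only the methyl ketone reacts. The mildly acidic work-up avoids lactonisation of the γ,δ-unsaturated acid.

Step 4
Reactants: 5 (3R)-6-methyl-3-(prop-1-en-2-yl)hept-6-enoic acid
Product: 7 (3S)-3-(iodomethyl)-2,6-dimethylhepta-1,6-diene, via thiohydroxamate ester 6 (not isolated)
Conditions: N-hydroxypyridine-2-thione, DCC, 4-(dimethylamino)pyridine (cat.), CH2Cl2, 0 °C → rt, dark; filter, then CHI3 (1.5 equiv), benzene, hν (tungsten lamp), 25–40 °C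
Reagents that add atoms: iodoform, IC(I)I
Why: Barton decarboxylative iodination: photolysis of ester 6 releases CO2 and a primary radical, which should abstract iodine from iodoform much faster than it can add to either pendant alkene. The stereocentre is β to the radical, stays tetrahedral and keeps its spatial arrangement (the descriptor changes to S only because CH2I outranks isopropenyl).

Step 5
Reactants: 8 phloroglucinol; 9 3-hydroxybenzoic acid
Product: 10 (3-hydroxyphenyl)(2,4,6-trihydroxyphenyl)methanone
Conditions: P2O5–MeSO3H (1:10 w/w), 70 °C; ice-water quench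
Reagents that add atoms: none
Why: Friedel–Crafts acylation of the most electron-rich arene by the activated acid. The three positions of 8 are equivalent, the first acyl group deactivates the ring against a second, and the carboxyl-deactivated ring of 9 does not compete.

Step 6
Reactants: 10 (3-hydroxyphenyl)(2,4,6-trihydroxyphenyl)methanone
Product: 11 (2,6-dihydroxy-4-methoxyphenyl)(3-hydroxyphenyl)methanone
Conditions: Me2SO4 (1.0 equiv), KHCO3 (1.2 equiv), DMF, 25 °C
Reagents that add atoms: dimethyl sulfate, COS(=O)(=O)OC
Why: Williamson methylation under acidity control: the hydroxyl para to the ketone is a vinylogous acid and the only phenol that hydrogencarbonate ionises usefully, while the two hydrogen-bonded ortho phenols and the ordinary ring-B phenol stay protonated. This follows the classical selective 4-O-methylation of 2,4,6-trihydroxyaryl ketones.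

Step 7
Reactants: 11 (2,6-dihydroxy-4-methoxyphenyl)(3-hydroxyphenyl)methanone
Product: 12 (3-bromo-2,6-dihydroxy-4-methoxyphenyl)(3-hydroxyphenyl)methanone
Conditions: NBS (1.0 equiv), MeCN, −30 → 0 °C
Reagents that add atoms: N-bromosuccinimide, O=C1CCC(=O)N1Br
Why: Electrophilic aromatic bromination: the two free positions of ring A are equivalent and far more activated than any position of ring B, and the first bromine lowers the reactivity enough for monosubstitution with one equivalent.

Step 8
Reactants: 12 (3-bromo-2,6-dihydroxy-4-methoxyphenyl)(3-hydroxyphenyl)methanone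
Product: 13 (3-bromo-2,6-dihydroxy-5-iodo-4-methoxyphenyl)(3-hydroxyphenyl)methanone
Conditions: NIS (1.05 equiv), MeCN, 0 °C → rt
Reagents that add atoms: N-iodosuccinimide, O=C1CCC(=O)N1I
Why: Electrophilic aromatic iodination at the last free, still doubly activated position of ring A. Iodine is introduced after bromine so that no ipso-exchange of an aryl iodide by the stronger electrophile can occur.

Step 9
Reactants: 13 (3-bromo-2,6-dihydroxy-5-iodo-4-methoxyphenyl)(3-hydroxyphenyl)methanone
Product: 14 {3-bromo-2,6-bis[(tert-butyldimethylsilyl)oxy]-5-iodo-4-methoxyphenyl}{3-[(tert-butyldimethylsilyl)oxy]phenyl}methanone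
Conditions: TBSOTf (4.5 equiv), 2,6-lutidine (6 equiv), CH2Cl2, 0 °C → rt
Reagents that add atoms: tert-butyldimethylsilyl trifluoromethanesulfonate, CC(C)(C)[Si](C)(C)OS(=O)(=O)C(F)(F)F
Why: Silylation with the silyl triflate, which is reactive enough for hydrogen-bonded phenols flanked on both sides. All three phenols receive the same group, so the two ortho oxygens need no differentiation and one fluoride treatment frees them together later.

Step 10
Reactants: 14 {3-bromo-2,6-bis[(tert-butyldimethylsilyl)oxy]-5-iodo-4-methoxyphenyl}{3-[(tert-butyldimethylsilyl)oxy]phenyl}methanone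
Product: 15 {3-bromo-2,6-bis[(tert-butyldimethylsilyl)oxy]-4-methoxy-5-(3-methylbut-2-en-1-yl)phenyl}{3-[(tert-butyldimethylsilyl)oxy]phenyl}methanone
Conditions: tributyl(3-methylbut-2-en-1-yl)stannane (1.3 equiv), Pd(PPh3)4 (5 mol %), DMF, 80 °C
Reagents that add atoms: tributyl(3-methylbut-2-en-1-yl)stannane, CCCC[Sn](CCCC)(CCCC)CC=C(C)C
Why: Stille coupling: zerovalent palladium inserts into the C–I bond much faster than into the C–Br bond, and prenylstannanes normally deliver the group through the primary carbon. The neutral conditions spare the aryl silyl ethers and the ketone.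

Step 11
Reactants: 15 {3-bromo-2,6-bis[(tert-butyldimethylsilyl)oxy]-4-methoxy-5-(3-methylbut-2-en-1-yl)phenyl}{3-[(tert-butyldimethylsilyl)oxy]phenyl}methanone; 7 (3S)-3-(iodomethyl)-2,6-dimethylhepta-1,6-diene
Product: 17 {2,6-bis[(tert-butyldimethylsilyl)oxy]-4-methoxy-3-(3-methylbut-2-en-1-yl)-5-[(2R)-5-methyl-2-(prop-1-en-2-yl)hex-5-en-1-yl]phenyl}{3-[(tert-butyldimethylsilyl)oxy]phenyl}methanone, via alkylzinc iodide 16 (not isolated)
Conditions: 7, Zn dust (activated with BrCH2CH2Br and Me3SiCl), LiCl, THF, 25–40 °C; then 15, Pd(OAc)2 (5 mol %), SPhos (2-dicyclohexylphosphino-2′,6′-dimethoxybiphenyl, 10 mol %), THF, 25 → 50 °C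
Reagents that add atoms: none
Why: Negishi sp3–sp2 coupling: LiCl-assisted zinc insertion into the primary C–I bond gives 16, which couples with the di-ortho-substituted bromide under a bulky electron-rich biarylphosphine that favours reductive elimination over β-hydride elimination. C2′ is bonded neither to zinc nor to palladium and is carried through unchanged, and the alkylzinc does not add to the hindered diaryl ketone.

Step 12
Reactants: 17 {2,6-bis[(tert-butyldimethylsilyl)oxy]-4-methoxy-3-(3-methylbut-2-en-1-yl)-5-[(2R)-5-methyl-2-(prop-1-en-2-yl)hex-5-en-1-yl]phenyl}{3-[(tert-butyldimethylsilyl)oxy]phenyl}methanone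
Product: 20 {(3R)-3,7-dihydroxy-5-methoxy-2,2-dimethyl-6-[(2R)-5-methyl-2-(prop-1-en-2-yl)hex-5-en-1-yl]-3,4-dihydro-2H-chromen-8-yl}(3-hydroxyphenyl)methanone (CNP0307300.2), via silylated epoxide 18 (not isolated), via epoxy triphenol 19 (not isolated)
Conditions: 1,2:4,5-di-O-isopropylidene-β-D-erythro-2,3-hexodiulo-2,6-pyranose (D-fructose-derived Shi ketone, 0.3 equiv), KHSO5 (as 2KHSO5·KHSO4·K2SO4, 1.2 equiv, slow addition), K2CO3, Na2B4O7 buffer (pH 10.5), Bu4NHSO4, MeCN–CH2(OMe)2–H2O, 0 °C; extract, then HF·pyridine, pyridine, THF, 0 °C → rt; then camphor-10-sulfonic acid (0.1 equiv), CH2Cl2, 0 °C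
Reagents that add atoms: potassium peroxymonosulfate, [K+].[O-]S(=O)(=O)OO
Why: KHSO5 converts the ketone into a chiral dioxirane, which transfers oxygen to the trisubstituted alkene of 17 through a spiro transition state to give the (R)-epoxide 18, so C3 is set by the catalyst alone; the distant C2′ centre has no say, and any minor epoxide enantiomer ends up as a separable diastereomer of 20. HF·pyridine then removes the three aryl silyl groups without generating a phenoxide, giving 19. Camphorsulfonic acid protonates the epoxide, and the C8a hydroxyl attacks the tertiary carbon in 6-endo-tet mode, forming O1–C2 and closing the dihydropyran. The C3–O bond is not broken, so the (R) configuration of the epoxide becomes that of the carbinol. The closest known reaction type is the Shi epoxidation of silyl-protected ortho-prenylphenols followed by acid-promoted closure to 3-hydroxy-2,2-dimethylchromans. Chemoselectivity rests on the electrophilic dioxirane preferring the more substituted alkene, with limited oxidant and the reaction stopped short of full conversion. Regioselectivity on the arene is secured because the C5 oxygen is a methyl ether and only the C8a oxygen is ortho to the epoxide-bearing carbon, and the silyl groups prevent phenoxide 5-exo attack and phenol oxidation at pH 10.5. Ring size follows from the acid, which directs the nucleophile to the carbon that best carries positive charge and is weak enough to leave the two 1,1-disubstituted alkenes alone.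

## Compound list

1 | (R)-limonene, (4R)-1-methyl-4-(prop-1-en-2-yl)cyclohex-1-ene | CC1=CC[C@@H](CC1)C(=C)C | starting material
2 | (4R)-1-methyl-4-(prop-1-en-2-yl)-7,8,9-trioxabicyclo[4.2.1]nonane (secondary ozonide of 1, mixture at the two acetal carbons) | CC12CC[C@H](CC(O1)OO2)C(C)=C | intermediate (not isolated)
3 | (3R)-6-oxo-3-(prop-1-en-2-yl)heptanal | O=CC[C@@H](CCC(C)=O)C(C)=C | intermediate
4 | (3R)-6-oxo-3-(prop-1-en-2-yl)heptanoic acid | OC(=O)C[C@@H](CCC(C)=O)C(C)=C | intermediate
5 | (3R)-6-methyl-3-(prop-1-en-2-yl)hept-6-enoic acid | OC(=O)C[C@@H](CCC(C)=C)C(C)=C | intermediate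
6 | 2-thioxopyridin-1(2H)-yl (3R)-6-methyl-3-(prop-1-en-2-yl)hept-6-enoate | S=c1ccccn1OC(=O)C[C@@H](CCC(C)=C)C(C)=C | intermediate (not isolated)
7 | (3S)-3-(iodomethyl)-2,6-dimethylhepta-1,6-diene | IC[C@@H](CCC(C)=C)C(C)=C | intermediate
8 | phloroglucinol (benzene-1,3,5-triol) | Oc1cc(O)cc(O)c1 | starting material
9 | 3-hydroxybenzoic acid | O=C(O)c1cccc(O)c1 | starting material
10 | (3-hydroxyphenyl)(2,4,6-trihydroxyphenyl)methanone | O=C(c1cccc(O)c1)c1c(O)cc(O)cc1O | intermediate
11 | (2,6-dihydroxy-4-methoxyphenyl)(3-hydroxyphenyl)methanone | COc1cc(O)c(C(=O)c2cccc(O)c2)c(O)c1 | intermediate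
12 | (3-bromo-2,6-dihydroxy-4-methoxyphenyl)(3-hydroxyphenyl)methanone | COc1cc(O)c(C(=O)c2cccc(O)c2)c(O)c1Br | intermediate
13 | (3-bromo-2,6-dihydroxy-5-iodo-4-methoxyphenyl)(3-hydroxyphenyl)methanone | COc1c(I)c(O)c(C(=O)c2cccc(O)c2)c(O)c1Br | intermediate
14 | {3-bromo-2,6-bis[(tert-butyldimethylsilyl)oxy]-5-iodo-4-methoxyphenyl}{3-[(tert-butyldimethylsilyl)oxy]phenyl}methanone | COc1c(I)c(O[Si](C)(C)C(C)(C)C)c(C(=O)c2cccc(O[Si](C)(C)C(C)(C)C)c2)c(O[Si](C)(C)C(C)(C)C)c1Br | intermediate
15 | {3-bromo-2,6-bis[(tert-butyldimethylsilyl)oxy]-4-methoxy-5-(3-methylbut-2-en-1-yl)phenyl}{3-[(tert-butyldimethylsilyl)oxy]phenyl}methanone | COc1c(CC=C(C)C)c(O[Si](C)(C)C(C)(C)C)c(C(=O)c2cccc(O[Si](C)(C)C(C)(C)C)c2)c(O[Si](C)(C)C(C)(C)C)c1Br | intermediate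
16 | [(2S)-5-methyl-2-(prop-1-en-2-yl)hex-5-en-1-yl]zinc iodide | I[Zn]C[C@@H](CCC(C)=C)C(C)=C | intermediate (not isolated)
17 | {2,6-bis[(tert-butyldimethylsilyl)oxy]-4-methoxy-3-(3-methylbut-2-en-1-yl)-5-[(2R)-5-methyl-2-(prop-1-en-2-yl)hex-5-en-1-yl]phenyl}{3-[(tert-butyldimethylsilyl)oxy]phenyl}methanone | C=C(C)CC[C@H](Cc1c(O[Si](C)(C)C(C)(C)C)c(C(=O)c2cccc(O[Si](C)(C)C(C)(C)C)c2)c(O[Si](C)(C)C(C)(C)C)c(CC=C(C)C)c1OC)C(=C)C | intermediate
18 | {2,6-bis[(tert-butyldimethylsilyl)oxy]-3-{[(2R)-3,3-dimethyloxiran-2-yl]methyl}-4-methoxy-5-[(2R)-5-methyl-2-(prop-1-en-2-yl)hex-5-en-1-yl]phenyl}{3-[(tert-butyldimethylsilyl)oxy]phenyl}methanone | C=C(C)CC[C@H](Cc1c(O[Si](C)(C)C(C)(C)C)c(C(=O)c2cccc(O[Si](C)(C)C(C)(C)C)c2)c(O[Si](C)(C)C(C)(C)C)c(C[C@@H]2C(C)(C)O2)c1OC)C(=C)C | intermediate (not isolated)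
19 | {3-{[(2R)-3,3-dimethyloxiran-2-yl]methyl}-2,6-dihydroxy-4-methoxy-5-[(2R)-5-methyl-2-(prop-1-en-2-yl)hex-5-en-1-yl]phenyl}(3-hydroxyphenyl)methanone | C=C(C)CC[C@H](Cc1c(O)c(C(=O)c2cccc(O)c2)c(O)c(C[C@@H]2C(C)(C)O2)c1OC)C(=C)C | intermediate (not isolated)
20 | {(3R)-3,7-dihydroxy-5-methoxy-2,2-dimethyl-6-[(2R)-5-methyl-2-(prop-1-en-2-yl)hex-5-en-1-yl]-3,4-dihydro-2H-chromen-8-yl}(3-hydroxyphenyl)methanone (CNP0307300.2) | C=C(C)CC[C@H](Cc1c(O)c(C(=O)c2cccc(O)c2)c2c(c1OC)C[C@@H](O)C(C)(C)O2)C(=C)C | target

## Step count and least certain steps

Total: 12 steps. Longest linear sequence: 8 steps (steps 5–12, from phloroglucinol 8 and 3-hydroxybenzoic acid 9). The side-chain branch from (R)-limonene 1 is 4 steps (steps 1–4) and joins at step 11.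

**Step 12 (key step).**
- What may go wrong: once the prenyl alkene is consumed the dioxirane may go on to oxidise the two 1,1-disubstituted alkenes. After desilylation, attack at the secondary epoxide carbon (5-exo) or opening of the epoxide by fluoride may compete with the 6-endo closure.
- Fallback: the oxidation and ring closure are moved ahead of the attachment of the chain, so that no other alkene is present and the ring-size outcome can be settled on a simple compound. It sets out from 15 and rejoins the route at 20. Bromide 15 is epoxidised under the same conditions to the silylated epoxide F1. HF·pyridine frees the epoxy triphenol F2, and camphorsulfonic acid closes it to the bromochromanol F3. TBSOTf and 2,6-lutidine convert F3 into the tris-silyl ether F4 (two phenols and the C3 hydroxyl). F4 is coupled with alkylzinc 16 under the conditions of step 11 to give the silylated chroman F5, and Bu4NF in THF releases 20.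

**Step 4.**
- What may go wrong: if iodine transfer is slow, the primary radical may cyclise onto the alkene five atoms away or be captured by a second ester molecule, and the diiodomethyl chain carrier may add to the alkenes.
- Fallback: the radical is captured instead by a persistent radical, which reacts at close to the diffusion limit and leaves no chain carrier, and the halide is then made by ionic substitution. It sets out from 5 and rejoins at 7. Acid 5 is converted into ester 6 as before, and 6 is photolysed with 2,2,6,6-tetramethylpiperidin-1-oxyl to give the alkoxyamine F6. Zn in acetic acid cleaves the N–O bond to the alcohol F7, and I2, PPh3 and imidazole convert F7 into 7.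

**Step 11.**
- What may go wrong: oxidative addition and transmetalation at the bromide flanked by OMe and OTBS may be slow, leaving time for β-hydride elimination from the alkylpalladium (loss of the chain as a diene, reduction of the arene) and for homocoupling.
- Fallback: the order of the two couplings is reversed so that the demanding sp3 coupling meets the more reactive C–I bond. It sets out from 14 and rejoins at 17. Iodide 14 is coupled with 16 at room temperature to give the bromide F8. The prenyl group is then introduced at the C–Br bond of F8 by Stille coupling with the same stannane under more forcing conditions (Pd(PtBu3)2, toluene, 100 °C), giving 17. Because the two halogen positions are equivalent in the core, the same compound results.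

**Step 10.**
- What may go wrong: allyl transposition may deliver the 1,1-dimethylallyl isomer, and some insertion into the C–Br bond may erode the iodide selectivity.
- Fallback: a group with no regiochemical ambiguity is introduced first and then converted. It sets out from 14 and rejoins at 15. Stille coupling of 14 with allyltributylstannane gives the allyl arene F9. Cross-metathesis of F9 with excess 2-methylbut-2-ene and the second-generation Grubbs catalyst RuCl2(=CHPh)(H2IMes)(PCy3) in CH2Cl2 at 40 °C gives 15.

**Step 6.**
- What may go wrong: methylation may spread to the ring-B phenol or to a second ring-A oxygen.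
- Fallback: the selection is made by leaving-group ability instead. It sets out from 10 and rejoins at 11. Ac2O and pyridine give the tetraacetate F10. Thiophenol and imidazole in N-methylpyrrolidone remove only the acetate para to the ketone, giving the phenol F11. Me3SiCHN2 in MeOH–toluene methylates it to the methoxy triacetate F12, and K2CO3 in MeOH removes the remaining acetates to give 11.

## Further compounds

F1 | step 12 | {3-bromo-2,6-bis[(tert-butyldimethylsilyl)oxy]-5-{[(2R)-3,3-dimethyloxiran-2-yl]methyl}-4-methoxyphenyl}{3-[(tert-butyldimethylsilyl)oxy]phenyl}methanone | COc1c(C[C@@H]2C(C)(C)O2)c(O[Si](C)(C)C(C)(C)C)c(C(=O)c2cccc(O[Si](C)(C)C(C)(C)C)c2)c(O[Si](C)(C)C(C)(C)C)c1Br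
F2 | step 12 | (3-bromo-5-{[(2R)-3,3-dimethyloxiran-2-yl]methyl}-2,6-dihydroxy-4-methoxyphenyl)(3-hydroxyphenyl)methanone | COc1c(C[C@@H]2C(C)(C)O2)c(O)c(C(=O)c2cccc(O)c2)c(O)c1Br
F3 | step 12 | [(3R)-6-bromo-3,7-dihydroxy-5-methoxy-2,2-dimethyl-3,4-dihydro-2H-chromen-8-yl](3-hydroxyphenyl)methanone | Brc1c(O)c(C(=O)c2cccc(O)c2)c2c(c1OC)C[C@@H](O)C(C)(C)O2
F4 | step 12 | {(3R)-6-bromo-3,7-bis[(tert-butyldimethylsilyl)oxy]-5-methoxy-2,2-dimethyl-3,4-dihydro-2H-chromen-8-yl}{3-[(tert-butyldimethylsilyl)oxy]phenyl}methanone | Brc1c(O[Si](C)(C)C(C)(C)C)c(C(=O)c2cccc(O[Si](C)(C)C(C)(C)C)c2)c2c(c1OC)C[C@@H](O[Si](C)(C)C(C)(C)C)C(C)(C)O2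
F5 | step 12 | {(3R)-3,7-bis[(tert-butyldimethylsilyl)oxy]-5-methoxy-2,2-dimethyl-6-[(2R)-5-methyl-2-(prop-1-en-2-yl)hex-5-en-1-yl]-3,4-dihydro-2H-chromen-8-yl}{3-[(tert-butyldimethylsilyl)oxy]phenyl}methanone | C=C(C)CC[C@H](Cc1c(O[Si](C)(C)C(C)(C)C)c(C(=O)c2cccc(O[Si](C)(C)C(C)(C)C)c2)c2c(c1OC)C[C@@H](O[Si](C)(C)C(C)(C)C)C(C)(C)O2)C(=C)C
F6 | step 4 | 2,2,6,6-tetramethyl-1-{[(2S)-5-methyl-2-(prop-1-en-2-yl)hex-5-en-1-yl]oxy}piperidine | CC1(C)CCCC(C)(C)N1OC[C@@H](CCC(C)=C)C(C)=C
F7 | step 4 | (2S)-5-methyl-2-(prop-1-en-2-yl)hex-5-en-1-ol | OC[C@@H](CCC(C)=C)C(C)=C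
F8 | step 11 | {3-bromo-2,6-bis[(tert-butyldimethylsilyl)oxy]-4-methoxy-5-[(2R)-5-methyl-2-(prop-1-en-2-yl)hex-5-en-1-yl]phenyl}{3-[(tert-butyldimethylsilyl)oxy]phenyl}methanone | C=C(C)CC[C@H](Cc1c(O[Si](C)(C)C(C)(C)C)c(C(=O)c2cccc(O[Si](C)(C)C(C)(C)C)c2)c(O[Si](C)(C)C(C)(C)C)c(Br)c1OC)C(=C)C
F9 | step 10 | {3-bromo-2,6-bis[(tert-butyldimethylsilyl)oxy]-4-methoxy-5-(prop-2-en-1-yl)phenyl}{3-[(tert-butyldimethylsilyl)oxy]phenyl}methanone | COc1c(CC=C)c(O[Si](C)(C)C(C)(C)C)c(C(=O)c2cccc(O[Si](C)(C)C(C)(C)C)c2)c(O[Si](C)(C)C(C)(C)C)c1Br
F10 | step 6 | 2-(3-acetoxybenzoyl)benzene-1,3,5-triyl triacetate | CC(=O)Oc1cccc(c1)C(=O)c1c(OC(C)=O)cc(OC(C)=O)cc1OC(C)=O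
F11 | step 6 | 2-(3-acetoxybenzoyl)-5-hydroxy-1,3-phenylene diacetate | CC(=O)Oc1cccc(c1)C(=O)c1c(OC(C)=O)cc(O)cc1OC(C)=O
F12 | step 6 | 2-(3-acetoxybenzoyl)-5-methoxy-1,3-phenylene diacetate | COc1cc(OC(C)=O)c(C(=O)c2cccc(OC(C)=O)c2)c(OC(C)=O)c1
A1 | alternative 1 | 2-{[(tert-butyldimethylsilyl)oxy][3-(triisopropylsilyloxy)phenyl]methyl}-5-methoxy-4-(3-methylbut-2-en-1-yl)-6-[(2R)-5-methyl-2-(prop-1-en-2-yl)hex-5-en-1-yl]-3-(triisopropylsilyloxy)phenol | C=C(C)CC[C@H](Cc1c(O)c(C(O[Si](C)(C)C(C)(C)C)c2cccc(O[Si](C(C)C)(C(C)C)C(C)C)c2)c(O[Si](C(C)C)(C(C)C)C(C)C)c(CC=C(C)C)c1OC)C(=C)C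
A2 | alternative 1 | 3-methoxy-2-(3-methylbut-2-en-1-yl)-4-[(2R)-5-methyl-2-(prop-1-en-2-yl)hex-5-en-1-yl]cyclobut-2-en-1-one | COC1=C(CC=C(C)C)C(=O)C1C[C@@H](CCC(C)=C)C(C)=C
A3 | alternative 1 | tert-butyldimethyl({1-[3-(triisopropylsilyloxy)phenyl]-3-(triisopropylsilyloxy)prop-2-yn-1-yl}oxy)silane | CC(C)[Si](OC#CC(O[Si](C)(C)C(C)(C)C)c1cccc(O[Si](C(C)C)(C(C)C)C(C)C)c1)(C(C)C)C(C)C
A4 | alternative 2 | {2,4,6-trihydroxy-3-(3-methylbut-2-en-1-yl)-5-[(2R)-5-methyl-2-(prop-1-en-2-yl)hex-5-en-1-yl]phenyl}[3-(prop-2-en-1-yloxy)phenyl]methanone | C=C(C)CC[C@H](Cc1c(O)c(C(=O)c2cccc(OCC=C)c2)c(O)c(CC=C(C)C)c1O)C(=C)C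
A5 | alternative 2 | methyl 2-(3-methylbut-2-en-1-yl)-4-[(2R)-5-methyl-2-(prop-1-en-2-yl)hex-5-en-1-yl]-3,5,7-trioxo-7-[3-(prop-2-en-1-yloxy)phenyl]heptanoate | COC(=O)C(CC=C(C)C)C(=O)C(C[C@@H](CCC(C)=C)C(C)=C)C(=O)CC(=O)c1cccc(OCC=C)c1
A6 | alternative 3 | {(3R)-5,7-dimethoxy-3-(methoxymethoxy)-2,2-dimethyl-6-[(2R)-5-methyl-2-(prop-1-en-2-yl)hex-5-en-1-yl]-3,4-dihydro-2H-chromen-8-yl}[3-(triisopropylsilyloxy)phenyl]methanone | C=C(C)CC[C@H](Cc1c(OC)c(C(=O)c2cccc(O[Si](C(C)C)(C(C)C)C(C)C)c2)c2c(c1OC)C[C@@H](OCOC)C(C)(C)O2)C(=C)C
A7 | alternative 3 | {2-fluoro-3-[(2R)-3-hydroxy-2-(methoxymethoxy)-3-methylbutyl]-4,6-dimethoxy-5-[(2R)-5-methyl-2-(prop-1-en-2-yl)hex-5-en-1-yl]phenyl}[3-(triisopropylsilyloxy)phenyl]methanone | C=C(C)CC[C@H](Cc1c(OC)c(C(=O)c2cccc(O[Si](C(C)C)(C(C)C)C(C)C)c2)c(F)c(C[C@@H](OCOC)C(C)(C)O)c1OC)C(=C)C
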